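**Retrosynthetic overview**
1. The target comes from its hexa-TBS ether by fluoride desilylation (TBS = tert-butyldimethylsilyl); no skeletal change.
2. Ring B (C1–C2–C3–C4–C4a–C8a), the only ring built, is closed last by C1–C8a bond formation in an acyclic (E,E)-2,3-bis(arylidene)-1,4-diaryl-1,4-dione. A chiral Brønsted acid sets C1 and kinetic enol protonation sets C2 cis.
3. Key disconnection: the two aroyl C=O bonds. Each is made by oxygen transfer from an aldehyde to one terminus of a 1,4-diarylbuta-1,3-diyne (carbonyl–alkyne metathesis through an oxetene), which also delivers each arylidene as the E isomer.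
4. Building blocks: the diyne from oxidative homocoupling of two molecules of an arylalkynylsilane (silylated 4-bromophenol plus trimethylsilylacetylene); the ring C aldehyde from 3-methoxycatechol (silylation, ortho-lithiation/formylation); the ring A aldehyde from 5-hydroxyvanillin (silylation).
5. Rings A, C and both 4-hydroxyphenyl rings are bought as benzenes; order of ring formation: ring B only (step 8).

Assumption: the target is taken exactly as the SMILES reads, i.e. (1S,2S), C1 aryl and C2 aroyl cis, methoxy at C8 next to C1. In step 8 whichever enantiomer of the acid delivers this configuration is used; the first run shows the sense of induction.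

**Step 1**
Reactants: 1 3-methoxycatechol
Product: 2 1,2-bis(tert-butyldimethylsilyloxy)-3-methoxybenzene
Conditions: TBSCl (2.4 equiv), imidazole (5 equiv), DMF, 23 °C
Reagents that add atoms: tert-butyldimethylsilyl chloride (TBSCl), CC(C)(C)[Si](C)(C)Cl
Why: Imidazole-mediated O-silylation of both phenols (substitution at silicon); the bulky silyl ethers later keep lithiation and ring closure away from the positions next to them; no stereocentre.

**Step 2**
Reactants: 2 1,2-bis(tert-butyldimethylsilyloxy)-3-methoxybenzene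
Product: 5 3,4-bis(tert-butyldimethylsilyloxy)-2-methoxybenzaldehyde, via aryllithium 3 (not isolated), via lithium hemiaminal alkoxide 4 (not isolated)
Conditions: n-BuLi (1.2 equiv), TMEDA, Et2O, 0 to 23 °C; DMF, −78 to 0 °C; aq. NH4Cl
Reagents that add atoms: N,N-dimethylformamide (DMF), CN(C)C=O
Why: Directed ortho-metalation, in which the methoxy group steers n-BuLi to its only free ortho position (the silyloxy groups do not direct and shield their own ortho C–H), followed by formylation of the aryllithium with DMF; no stereocentre.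

**Step 3**
Reactants: 6 3,4-dihydroxy-5-methoxybenzaldehyde (5-hydroxyvanillin)
Product: 7 3,4-bis(tert-butyldimethylsilyloxy)-5-methoxybenzaldehyde
Conditions: TBSCl (2.4 equiv), imidazole (5 equiv), DMF, 23 °C
Reagents that add atoms: tert-butyldimethylsilyl chloride (TBSCl), CC(C)(C)[Si](C)(C)Cl
Why: Standard imidazole-mediated O-silylation of the catechol; the aldehyde is untouched; no stereocentre.

**Step 4**
Reactants: 8 (4-bromophenoxy)(tert-butyl)dimethylsilane; 9 ethynyltrimethylsilane
Product: 10 tert-butyldimethyl{4-[(trimethylsilyl)ethynyl]phenoxy}silane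
Conditions: Pd(PhCN)2Cl2 (3 mol %), P(t-Bu)3 (6 mol %), CuI (2 mol %), i-Pr2NH, 1,4-dioxane, 23 °C
Reagents that add atoms: none
Why: Sonogashira coupling; the bulky electron-rich phosphine lets the electron-rich aryl bromide couple at room temperature and the amine base leaves the aryl silyl ether intact.

**Step 5**
Reactants: 10 tert-butyldimethyl{4-[(trimethylsilyl)ethynyl]phenoxy}silane (2 equiv; two molecules are joined)
Product: 12 1,4-bis[4-(tert-butyldimethylsilyloxy)phenyl]buta-1,3-diyne, via copper acetylide 11 (not isolated)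
Conditions: CuCl (1.0 equiv per alkynylsilane), DMF, air, 60 °C
Reagents that add atoms: a second molecule of 10, tert-butyldimethyl{4-[(trimethylsilyl)ethynyl]phenoxy}silane, CC(C)(C)[Si](C)(C)Oc1ccc(C#C[Si](C)(C)C)cc1
Why: Silicon-to-copper transmetalation of the alkynylsilane followed by Glaser-type oxidative homocoupling in air, in which two molecules of 10 each lose their trimethylsilyl group and are joined alkyne carbon to alkyne carbon; no fluoride or alkoxide is present, so the aryl silyl ethers survive.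

**Step 6**
Reactants: 12 1,4-bis[4-(tert-butyldimethylsilyloxy)phenyl]buta-1,3-diyne; 5 3,4-bis(tert-butyldimethylsilyloxy)-2-methoxybenzaldehyde
Product: 14 (E)-2-{[3,4-bis(tert-butyldimethylsilyloxy)-2-methoxyphenyl]methylidene}-1,4-bis[4-(tert-butyldimethylsilyloxy)phenyl]but-3-yn-1-one, via oxetene 13 (not isolated)
Conditions: In(OTf)3 (10 mol %), 4 Å MS, ClCH2CH2Cl, 50 °C; 12 in 1.5-fold excess (recovered)
Reagents that add atoms: none
Why: Lewis acid-catalysed carbonyl–alkyne metathesis ([2+2] to an oxetene, then 4π ring opening), a reaction established for aryl alkynes with aryl aldehydes but not yet demonstrated on a conjugated diyne: the inner diyne carbon attacks the activated aldehyde, the vinyl cation stabilised by the 4-silyloxyphenyl group is captured by oxygen (the new C–O bond that becomes the aroyl C=O, the same polarity as Markovnikov hydration of diaryl diynes), and the oxetene opens to the E-enone; the product alkyne is deactivated, so mono-reaction is expected.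

**Step 7**
Reactants: 14 the enynone of step 6; 7 3,4-bis(tert-butyldimethylsilyloxy)-5-methoxybenzaldehyde
Product: 16 (2E,3E)-2-{[3,4-bis(tert-butyldimethylsilyloxy)-2-methoxyphenyl]methylidene}-3-{[3,4-bis(tert-butyldimethylsilyloxy)-5-methoxyphenyl]methylidene}-1,4-bis[4-(tert-butyldimethylsilyloxy)phenyl]butane-1,4-dione, via oxetene 15 (not isolated)
Conditions: In(OTf)3 (20 mol %), 4 Å MS, ClCH2CH2Cl, 70 °C; 7 (1.5 equiv); stopped at full conversion of 14
Reagents that add atoms: none
Why: Second carbonyl–alkyne metathesis of the same type on the remaining aryl alkyne (an enynone, a further untested substrate class), now with the more electrophilic, ortho-unhindered aldehyde 7; oxygen again ends on the carbon bearing the 4-silyloxyphenyl group and the oxetene opens to the E-arylidene, while the Lewis acid finishes on the ring A-side carbonyl, which does not by itself trigger ring closure.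

**Step 8**
Reactants: 16 the (2E,3E)-bis(arylidene)dione of step 7
Product: 18 {(1S,2S)-6,7-bis(tert-butyldimethylsilyloxy)-1-[3,4-bis(tert-butyldimethylsilyloxy)-2-methoxyphenyl]-8-methoxy-1,2-dihydronaphthalene-2,3-diyl}bis{[4-(tert-butyldimethylsilyloxy)phenyl]methanone} (C1 aryl and C2 aroyl cis), via dienol 17 (not isolated)
Conditions: 3,3'-bis(2,4,6-triisopropylphenyl)-1,1'-binaphthalene-2,2'-diyl N-(trifluoromethanesulfonyl)phosphoramide (C51H57F3NO5PS, 10 mol %; enantiomer chosen for the 1S configuration of 18), 5 Å MS, toluene, −20 to 0 °C, argon; cold silica filtration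
Reagents that add atoms: none
Why: Proposed new method: catalytic enantioselective cationic 6π-type (vinylogous Friedel–Crafts) ring closure of a 2,3-bis(arylidene)-1,4-dione with kinetic enol protonation — the chiral acid protonates the more basic C2 aroyl oxygen (conjugated to ring C), giving an ion-paired hydroxyallyl cation with positive charge at C1 (stabilised by the ortho-methoxy and para-silyloxy groups of ring C); ring A, held on the same side by the E-arylidene geometry, attacks C1 through its CH next to the methoxy group (para to the C6 silyloxy donor; the other ortho CH is shielded by the neighbouring silyl ether, and ring C cannot compete because its only free ortho carbon is para to a doubly flanked, twisted silyloxy group and the C4 cation is less stabilised), the chiral counter-anion selecting one helical conformer of the twisted diene and so the 1S configuration; loss of the C8a proton gives dienol 17, which the acid protonates at C2 anti to the pseudoaxial C1 aryl group (pushed axial by the C8 methoxy), giving the less stable cis (2S) ketone under kinetic control at low temperature; closest known reaction types are the chiral N-triflylphosphoramide-catalysed Nazarov cyclisation with kinetic cis protonation and the racemic triflic acid cyclisation of dibenzylidenesuccinates to 1-aryl-1,2-dihydronaphthalenes.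

**Step 9**
Reactants: 18 the hexa-TBS ether of step 8
Product: 19 [(1S,2S)-1-(3,4-dihydroxy-2-methoxyphenyl)-6,7-dihydroxy-8-methoxy-1,2-dihydronaphthalene-2,3-diyl]bis[(4-hydroxyphenyl)methanone]
Conditions: Et3N·3HF (excess), THF–MeCN, 0 to 23 °C, argon, degassed solvents; pH 6 phosphate work-up
Reagents that add atoms: none
Why: Fluoride-driven cleavage of the six aryl silyl ethers (Si–F bond formation) under weakly acidic, base-free conditions, so the enolisable C2 centre set kinetically in step 8 is not epimerised and the catechols are not oxidised; C1 is not enolisable.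

**Compound list**
1 | 3-methoxycatechol (3-methoxybenzene-1,2-diol) | COc1cccc(O)c1O | starting material
2 | 1,2-bis(tert-butyldimethylsilyloxy)-3-methoxybenzene | COc1cccc(O[Si](C)(C)C(C)(C)C)c1O[Si](C)(C)C(C)(C)C | intermediate
3 | [3,4-bis(tert-butyldimethylsilyloxy)-2-methoxyphenyl]lithium | COc1c([Li])ccc(O[Si](C)(C)C(C)(C)C)c1O[Si](C)(C)C(C)(C)C | intermediate (not isolated)
4 | lithium [3,4-bis(tert-butyldimethylsilyloxy)-2-methoxyphenyl](dimethylamino)methanolate (racemic) | COc1c(C([O-])N(C)C)ccc(O[Si](C)(C)C(C)(C)C)c1O[Si](C)(C)C(C)(C)C.[Li+] | intermediate (not isolated)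
5 | 3,4-bis(tert-butyldimethylsilyloxy)-2-methoxybenzaldehyde | COc1c(C=O)ccc(O[Si](C)(C)C(C)(C)C)c1O[Si](C)(C)C(C)(C)C | intermediate
6 | 3,4-dihydroxy-5-methoxybenzaldehyde (5-hydroxyvanillin) | COc1cc(C=O)cc(O)c1O | starting material
7 | 3,4-bis(tert-butyldimethylsilyloxy)-5-methoxybenzaldehyde | COc1cc(C=O)cc(O[Si](C)(C)C(C)(C)C)c1O[Si](C)(C)C(C)(C)C | intermediate
8 | (4-bromophenoxy)(tert-butyl)dimethylsilane | CC(C)(C)[Si](C)(C)Oc1ccc(Br)cc1 | starting material
9 | ethynyltrimethylsilane | C#C[Si](C)(C)C | starting material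
10 | tert-butyldimethyl{4-[(trimethylsilyl)ethynyl]phenoxy}silane | CC(C)(C)[Si](C)(C)Oc1ccc(C#C[Si](C)(C)C)cc1 | intermediate
11 | {[4-(tert-butyldimethylsilyloxy)phenyl]ethynyl}copper | CC(C)(C)[Si](C)(C)Oc1ccc(C#C[Cu])cc1 | intermediate (not isolated)
12 | 1,4-bis[4-(tert-butyldimethylsilyloxy)phenyl]buta-1,3-diyne | CC(C)(C)[Si](C)(C)Oc1ccc(C#CC#Cc2ccc(O[Si](C)(C)C(C)(C)C)cc2)cc1 | intermediate
13 | 2-[3,4-bis(tert-butyldimethylsilyloxy)-2-methoxyphenyl]-4-[4-(tert-butyldimethylsilyloxy)phenyl]-3-{[4-(tert-butyldimethylsilyloxy)phenyl]ethynyl}-2H-oxete (racemic) | COc1c(C2OC(c3ccc(O[Si](C)(C)C(C)(C)C)cc3)=C2C#Cc2ccc(O[Si](C)(C)C(C)(C)C)cc2)ccc(O[Si](C)(C)C(C)(C)C)c1O[Si](C)(C)C(C)(C)C | intermediate (not isolated)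
14 | (E)-2-{[3,4-bis(tert-butyldimethylsilyloxy)-2-methoxyphenyl]methylidene}-1,4-bis[4-(tert-butyldimethylsilyloxy)phenyl]but-3-yn-1-one (aryl cis to the alkynyl group) | COc1c(/C=C(\C#Cc2ccc(O[Si](C)(C)C(C)(C)C)cc2)C(=O)c2ccc(O[Si](C)(C)C(C)(C)C)cc2)ccc(O[Si](C)(C)C(C)(C)C)c1O[Si](C)(C)C(C)(C)C | intermediate
15 | (E)-3-[3,4-bis(tert-butyldimethylsilyloxy)-2-methoxyphenyl]-2-{2-[3,4-bis(tert-butyldimethylsilyloxy)-5-methoxyphenyl]-4-[4-(tert-butyldimethylsilyloxy)phenyl]-2H-oxet-3-yl}-1-[4-(tert-butyldimethylsilyloxy)phenyl]prop-2-en-1-one (racemic at the oxete CH) | COc1cc(C2OC(c3ccc(O[Si](C)(C)C(C)(C)C)cc3)=C2/C(=C\c2ccc(O[Si](C)(C)C(C)(C)C)c(O[Si](C)(C)C(C)(C)C)c2OC)C(=O)c2ccc(O[Si](C)(C)C(C)(C)C)cc2)cc(O[Si](C)(C)C(C)(C)C)c1O[Si](C)(C)C(C)(C)C | intermediate (not isolated)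
16 | (2E,3E)-2-{[3,4-bis(tert-butyldimethylsilyloxy)-2-methoxyphenyl]methylidene}-3-{[3,4-bis(tert-butyldimethylsilyloxy)-5-methoxyphenyl]methylidene}-1,4-bis[4-(tert-butyldimethylsilyloxy)phenyl]butane-1,4-dione (each aryl trans to its neighbouring carbonyl) | COc1c(/C=C(C(=O)c2ccc(O[Si](C)(C)C(C)(C)C)cc2)\C(=C/c2cc(OC)c(O[Si](C)(C)C(C)(C)C)c(O[Si](C)(C)C(C)(C)C)c2)C(=O)c2ccc(O[Si](C)(C)C(C)(C)C)cc2)ccc(O[Si](C)(C)C(C)(C)C)c1O[Si](C)(C)C(C)(C)C | intermediate
17 | C2 enol of 18: 1,2-dihydronaphthalene with C1 configured as in 18, an exocyclic C2=C(OH)[4-(tert-butyldimethylsilyloxy)phenyl] group (enol geometry undefined), the C3 aroyl group and the C3=C4 bond | COc1c([C@H]2c3c(cc(O[Si](C)(C)C(C)(C)C)c(O[Si](C)(C)C(C)(C)C)c3OC)C=C(C(=O)c3ccc(O[Si](C)(C)C(C)(C)C)cc3)C2=C(O)c2ccc(O[Si](C)(C)C(C)(C)C)cc2)ccc(O[Si](C)(C)C(C)(C)C)c1O[Si](C)(C)C(C)(C)C | intermediate (not isolated)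
18 | {(1S,2S)-6,7-bis(tert-butyldimethylsilyloxy)-1-[3,4-bis(tert-butyldimethylsilyloxy)-2-methoxyphenyl]-8-methoxy-1,2-dihydronaphthalene-2,3-diyl}bis{[4-(tert-butyldimethylsilyloxy)phenyl]methanone} (1,2-cis) | COc1c([C@H]2c3c(cc(O[Si](C)(C)C(C)(C)C)c(O[Si](C)(C)C(C)(C)C)c3OC)C=C(C(=O)c3ccc(O[Si](C)(C)C(C)(C)C)cc3)[C@H]2C(=O)c2ccc(O[Si](C)(C)C(C)(C)C)cc2)ccc(O[Si](C)(C)C(C)(C)C)c1O[Si](C)(C)C(C)(C)C | intermediate
19 | [(1S,2S)-1-(3,4-dihydroxy-2-methoxyphenyl)-6,7-dihydroxy-8-methoxy-1,2-dihydronaphthalene-2,3-diyl]bis[(4-hydroxyphenyl)methanone] (1,2-cis) | COc1c([C@H]2c3c(cc(O)c(O)c3OC)C=C(C(=O)c3ccc(O)cc3)[C@H]2C(=O)c2ccc(O)cc2)ccc(O)c1O | target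

**Step count**
Total steps: 9. Longest linear sequence: 6 steps (8 → 10 → 12 → 14 → 16 → 18 → 19, steps 4 to 9).

**Three steps most likely to fail**

Step 6. The hindered, electron-rich aldehyde 5 may react slowly with the diyne, and double addition or attack through the wrong alkyne carbon would waste material. Fallback (sets out from 10 and 5, comes back at 14): the C–Si bond of 10 is cleaved with AgNO3 (10 mol %) in acetone–water to give the terminal alkyne tert-butyl(4-ethynylphenoxy)dimethylsilane F1. F1 is lithiated (n-BuLi, THF, −78 °C) and added to aldehyde 5 to give the racemic propargylic alcohol 1-[3,4-bis(tert-butyldimethylsilyloxy)-2-methoxyphenyl]-3-[4-(tert-butyldimethylsilyloxy)phenyl]prop-2-yn-1-ol F2. A gold/molybdenum-catalysed Meyer–Schuster 1,3-hydroxyl shift intercepted by N-iodosuccinimide (Ph3PAuNTf2, MoO2(acac)2, NIS, CH2Cl2, 23 °C) turns F2 into the (Z)-α-iodoenone 3-[3,4-bis(tert-butyldimethylsilyloxy)-2-methoxyphenyl]-2-iodo-1-[4-(tert-butyldimethylsilyloxy)phenyl]prop-2-en-1-one F3. Sonogashira coupling of F3 with a second portion of F1 (Pd(PPh3)2Cl2, CuI, i-Pr2NH, THF, 23 °C) gives 14 with the alkene geometry retained.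

Step 7. The alkyne of 14 is cross-conjugated and hindered. The enone oxygen can attack the activated alkyne to give a furan, and once 16 exists the Lewis acid may start a racemic ring closure. Fallback (sets out from 7, using F1 and F3 of the step 6 fallback; comes back at 16): lithiated F1 is added to aldehyde 7 to give the racemic propargylic alcohol 1-[3,4-bis(tert-butyldimethylsilyloxy)-5-methoxyphenyl]-3-[4-(tert-butyldimethylsilyloxy)phenyl]prop-2-yn-1-ol F4. The same iodo-Meyer–Schuster reaction converts F4 into the (Z)-α-iodoenone 3-[3,4-bis(tert-butyldimethylsilyloxy)-5-methoxyphenyl]-2-iodo-1-[4-(tert-butyldimethylsilyloxy)phenyl]prop-2-en-1-one F5. F3 is stannylated (Me3SnSnMe3, Pd(PPh3)4, toluene, 80 °C) to the (Z)-α-stannylenone 3-[3,4-bis(tert-butyldimethylsilyloxy)-2-methoxyphenyl]-1-[4-(tert-butyldimethylsilyloxy)phenyl]-2-(trimethylstannyl)prop-2-en-1-one F6. Stille coupling of F6 with F5 (Pd2(dba)3, AsPh3, CuI, NMP, 23 to 50 °C) joins C2 to C3 with retention of both alkene geometries and gives 16.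

Step 8 (the new step). The acid may be too weak to close the ring, the enantioselectivity or the cis selectivity may be low, or the product may epimerise at C2 under the acid. Fallback with known chemistry (sets out from 16, comes back at 18): 16 is irradiated at 365 nm in degassed toluene at 23 °C. Conrotatory 6π photocyclisation gives the racemic 1,8a-dihydronaphthalene valence isomer of 16 (C1 aryl trans to the 8a hydrogen) F7. A thermal suprafacial [1,5]-hydrogen shift from C8a to C2 then gives the racemic cis-1,2-dihydronaphthalene, i.e. 18 together with its mirror image, the (1R,2R)-hexa-TBS ether ent-18 F8. The cis racemate is purified on silica from any trans isomer arising from E/Z photoisomerisation, and 18 is separated from F8 by preparative SFC on a chiral stationary phase.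

**Further compounds**
F1 | step 6 | tert-butyl(4-ethynylphenoxy)dimethylsilane | CC(C)(C)[Si](C)(C)Oc1ccc(C#C)cc1
F2 | step 6 | 1-[3,4-bis(tert-butyldimethylsilyloxy)-2-methoxyphenyl]-3-[4-(tert-butyldimethylsilyloxy)phenyl]prop-2-yn-1-ol (racemic) | COc1c(C(O)C#Cc2ccc(O[Si](C)(C)C(C)(C)C)cc2)ccc(O[Si](C)(C)C(C)(C)C)c1O[Si](C)(C)C(C)(C)C
F3 | step 6 | (Z)-3-[3,4-bis(tert-butyldimethylsilyloxy)-2-methoxyphenyl]-2-iodo-1-[4-(tert-butyldimethylsilyloxy)phenyl]prop-2-en-1-one | COc1c(/C=C(\I)C(=O)c2ccc(O[Si](C)(C)C(C)(C)C)cc2)ccc(O[Si](C)(C)C(C)(C)C)c1O[Si](C)(C)C(C)(C)C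
F4 | step 7 | 1-[3,4-bis(tert-butyldimethylsilyloxy)-5-methoxyphenyl]-3-[4-(tert-butyldimethylsilyloxy)phenyl]prop-2-yn-1-ol (racemic) | COc1cc(C(O)C#Cc2ccc(O[Si](C)(C)C(C)(C)C)cc2)cc(O[Si](C)(C)C(C)(C)C)c1O[Si](C)(C)C(C)(C)C
F5 | step 7 | (Z)-3-[3,4-bis(tert-butyldimethylsilyloxy)-5-methoxyphenyl]-2-iodo-1-[4-(tert-butyldimethylsilyloxy)phenyl]prop-2-en-1-one | COc1cc(/C=C(\I)C(=O)c2ccc(O[Si](C)(C)C(C)(C)C)cc2)cc(O[Si](C)(C)C(C)(C)C)c1O[Si](C)(C)C(C)(C)C
F6 | step 7 | (Z)-3-[3,4-bis(tert-butyldimethylsilyloxy)-2-methoxyphenyl]-1-[4-(tert-butyldimethylsilyloxy)phenyl]-2-(trimethylstannyl)prop-2-en-1-one | COc1c(/C=C(\[Sn](C)(C)C)C(=O)c2ccc(O[Si](C)(C)C(C)(C)C)cc2)ccc(O[Si](C)(C)C(C)(C)C)c1O[Si](C)(C)C(C)(C)C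
F7 | step 8 | 1,8a-dihydronaphthalene valence isomer of 16, C1 aryl trans to 8a-H (racemic; the enantiomer leading to 18 is drawn) | COC1=C(O[Si](C)(C)C(C)(C)C)C(O[Si](C)(C)C(C)(C)C)=CC2=CC(C(=O)c3ccc(O[Si](C)(C)C(C)(C)C)cc3)=C(C(=O)c3ccc(O[Si](C)(C)C(C)(C)C)cc3)[C@@H](c3ccc(O[Si](C)(C)C(C)(C)C)c(O[Si](C)(C)C(C)(C)C)c3OC)[C@@H]12
F8 | step 8 | ent-18, the (1R,2R)-hexa-TBS ether (1,2-cis) | COc1c([C@@H]2c3c(cc(O[Si](C)(C)C(C)(C)C)c(O[Si](C)(C)C(C)(C)C)c3OC)C=C(C(=O)c3ccc(O[Si](C)(C)C(C)(C)C)cc3)[C@@H]2C(=O)c2ccc(O[Si](C)(C)C(C)(C)C)cc2)ccc(O[Si](C)(C)C(C)(C)C)c1O[Si](C)(C)C(C)(C)C
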